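The numbers in the tables are simulated with made-up constants, and the scatter is random.

In a closed flask of constant volume the substrate charged is conserved, so at any moment its percentages must add up across the entries of one ledger. With partner at 1.05 equiv, substrate is the limiting reagent, and the books are kept on it.

| flask | substrate | partner | capture agent | free catalyst | second catalyst | remark | time |
|---|---|---|---|---|---|---|---|
| alder | 2.7 mM | 1.05 equiv | 20 mM | 1 mol% | 8.5 mol% | run made earlier |  |
| ash | 29 mM | 1.05 equiv | 20 mM | 1 mol% | 8.5 mol% | run made earlier |  |
| Wednesday's | 2.5 mM | 1.05 equiv | 20.0 mM | 1 mol% | 8.5 mol% |  | 8.0 h |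
| Tuesday's | 5.0 mM | 1.05 equiv | 20.0 mM | 1 mol% | 8.5 mol% |  | 8.0 h |
| Saturday's | 10 mM | 1.05 equiv | 20.0 mM | 1 mol% | 8.5 mol% |  | 8.0 h |
| Thursday's | 20 mM | 1.05 equiv | 20.0 mM | 1 mol% | 8.5 mol% |  | 8.0 h |
| Friday's | 40 mM | 1.05 equiv | 20.0 mM | 1 mol% | 8.5 mol% |  | 8.0 h |

| run | time / h | open intermediate / % | product / % | substrate / % |
|---|---|---|---|---|
| alder | 0.417 | 1.4 | 0.8 | 96.4 |
| alder | 0.833 | 6.8 | 1.6 | 94.3 |
| alder | 1.50 | 9.5 | 0.6 | 91.4 |
| alder | 3.00 | 16.4 | 0 | 82.3 |
| alder | 6.00 | 26.7 | 0 | 64.0 |
| ash | 0.417 | 23.1 | 3.8 | 73.2 |
| ash | 0.833 | 33.6 | 10.8 | 53.2 |
| ash | 1.50 | 37.5 | 26.5 | 32.5 |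
| ash | 3.00 | 32.4 | 50.8 | 9.5 |
| ash | 6.00 | 16.5 | 72.8 | 0.9 |

(each reading ± 1 percentage point)

- the earlier runs were read with a standard deviation of 1 percentage point
- "hardly changes" means that all values lie within two and a half points (for a concentration: within two and a half percent of the largest)

* amount of open intermediate at the end, in percent of the substrate charged for Wednesday's, Tuesday's, Saturday's, Thursday's, Friday's, in this order
* how that number moves from the first to the last of them (hardly changes / rises, then falls / falls all the way / falls, then rises / rises all the way)

The first entry is substrate still unspent. If its loss took no notice of the charge, the two earlier runs would keep the same percentage at the same time. They do not: at 1.50 h the alder run keeps 91.4 % and the ash run 32.5 %. Free catalyst is charged at 1 mol% of substrate, and within a run the loss looks pseudo-first-order, with a constant that grows with the charge. The useful quantity is therefore the logarithm of charged over left, divided by the time and by the charge, here called the clearance constant. The ash reading gives 25.8 L mol⁻¹ h⁻¹, and the last alder reading gives 27.5 L mol⁻¹ h⁻¹. With the ash value, substrate left at 8.0 h comes to 59.6 % in Wednesday's flask, 12.7 % in Saturday's and 1.60 % in Thursday's.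

The second entry is what the readings do not show. At 6.00 h the alder books lack 9.3 percentage points and the ash books 9.8 points; each gap carries the scatter of the readings behind it, and two gaps at two charges are not taken to show how this entry moves with the charge.

The third entry is product, which reads 0 % in the alder run and 72.8 % in the ash run at that time. Open intermediate is the remainder. For Wednesday's flask, with product and the unseen entry taken as in the alder run, my reckoning closes at 31.1 %, a figure to be shaded down because the unseen entry was read earlier than 8.0 h. Higher charges pass more substrate on, but the ash run already holds 16.5 % of open intermediate at 6.00 h and is falling, so I expect a rise and then a fall, without closing the middle entries.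

The forecast, lower than my figure for Wednesday's flask, reads 29 %, 40 %, 40 %, 20 % and 3 %, shape "rises, then falls", with the caution “The middle values are uncertain because the form of the slowdown is unknown.”

The flask gives 29.4 %, 42.4 %, 41.2 %, 19.5 % and 3.78 %, shape "rises, then falls".

    second catalyst + open intermediate ⇌ catalyst intermediate (K = 15.8 L mol⁻¹, k = 71.7 L mol⁻¹ min⁻¹)
    substrate + free catalyst → free catalyst + open intermediate (k = 43.1 L mol⁻¹ min⁻¹)
    open intermediate + capture agent → trapped intermediate (k = 0.0578 L mol⁻¹ min⁻¹)
    partner + catalyst intermediate → second catalyst + product (k = 13.1 L mol⁻¹ min⁻¹)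

Wednesday's flask ends with 9.87 % as trapped intermediate, the entry the readings could not show, and with 59.6 % of substrate against the 59.6 % reckoned. On Friday's flask the clearance constant puts substrate under 2 % of its charge after 3.79 h, and that flask crosses the line at 3.78 h.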